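(The runs stem from a simulated flask for an exercise; scatter was added.)

Start from what is asked of the west run: how much starting material it keeps when it is charged with 0.300 mM of free catalyst, a charge no earlier run has tried.

| flask | starting material | free catalyst | time |
|---|---|---|---|
| north-east | 300 mM | 0.600 mM |  |
| south-east | 120 mM | 0.600 mM |  |
| east | 900 mM | 0.600 mM |  |
| west | 600 mM | 0.300 mM | 73 min |

| run | time / min | [starting material] / mM |
|---|---|---|
| north-east run | 9.1 | 250 |
| north-east run | 18 | 208 |
| north-east run | 27 | 168 |
| north-east run | 36 | 141 |
| north-east run | 46 | 120 |
| north-east run | 55 | 101 |
| north-east run | 64 | 78 |
| north-east run | 73 | 68 |
| south-east run | 9.1 | 95 |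
| south-east run | 18 | 82 |
| south-east run | 27 | 66 |
| south-east run | 36 | 57 |
| south-east run | 46 | 48 |
| south-east run | 55 | 39 |
| south-east run | 64 | 26 |
| south-east run | 73 | 24 |
| east run | 9.1 | 760 |
| east run | 18 | 653 |
| east run | 27 | 547 |
| east run | 36 | 450 |
| east run | 46 | 381 |
| east run | 55 | 315 |
| east run | 64 | 263 |
| east run | 73 | 211 |

(each reading ± 3 mM)

- Overall: starting material -> product, with free catalyst as catalyst.
- Constant volume, constant temperature.
- The analysis sees a species whether free or bound.
- An order is taken over about fifteen percent of the charge, up and down.

- the power of [starting material] that the first rate follows, about the charge of the north-east run; measure it at two percent of starting material made into product (one fixed amount of product, the same in the runs compared)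
- the south-east run starts with 180 mM less of starting material than the north-east run, and with no product. Compared where both hold the same amount of starting material, once fifteen percent of what the south-east run was charged with has turned into product, is the south-east run faster, slower or alike (within a tenth)?
- starting material in the west run at 73 min, as a share of the starting material charged

Measure each stretch by its lifetime τ, the time elapsed divided by the natural logarithm of the fall in starting material; this is the inverse of a pseudo-first-order constant. Read it at both ends of the charges. The whole south-east run gives τ_S = 45.4 min. The east run, falling from 653 mM to 315 mM, gives τ_E = 50.8 min, the high-charge lifetime.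

Between these stretches the geometric-mean amount of starting material rises by a factor 8.45, while τ rises by 1.12. My order, from the ratio of their logarithms, is therefore 0.947. The north-east run after 46 min, at 120 mM, repeats τ_S to a factor 1.05, so I call the comparison alike.

For the west run, take τ_E, since its stretch covers the amounts the west run should pass through, and scale it inversely with catalyst: 102 min. The share exp(−t/τ) is then 48.7%. Go round once: that ends the west run near 292 mM, close to the end of the east stretch, so τ_E stands.

The forecast says order 0.91 (0.83 to 0.98), below mine; alike; and 49% (44% to 54%), on the ground that “rate is proportional to catalyst, which is untested”.

The flask gives order 0.95, alike, and 44.6%, each as the forecast allowed.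

    2 free catalyst ⇌ catalyst dimer, settled at all times (52800 /M)
    free catalyst + starting material → product + free catalyst (341.4 /M/min)
    free catalyst + starting material ⇌ idle catalyst-substrate complex, settled at all times (3.170 /M)
    free catalyst + impurity → spent catalyst

Turned back into a lifetime, the west share is 90.3 min, or 1.78 times τ_E. The west run without the impurity keeps 33.4%, a lifetime of 66.5 min, or 1.31 times τ_E. So the impurity, which at once removes 0.114 mM of the 0.300 mM of free catalyst charged to the west run, is why that run keeps more starting material than it does without the impurity, by 11 percentage points.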